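**Assumption:** the target is taken exactly as the SMILES encodes it, i.e. (4R,5R), with the C4 and C5 methyls trans and the side chain cis to the C5 methyl.

## Retrosynthetic overview

1. The butenolide is made last, by oxidising a 3-alkylfuran (singlet oxygen, then borohydride).
2. The (4R,5R)-enone comes from a catalytic asymmetric conjugate reduction of a mirror-symmetric 4-alkyl-3,4,5-trimethylcyclohexa-2,5-dienone; this single step sets both C4 and C5.
3. The dienone comes from bis-allylic oxidation of a 1,4-cyclohexadiene, joined to the chain by a Cu-catalysed sp3–sp3 coupling (ring-CH2–M plus the terminal allylic bromide of the chain).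
4. The quaternary carbon comes from Birch reductive methylation of 2,6-dimethylbenzoic acid; the arene becomes the carbocycle and the CO2H carbon becomes the first chain carbon.
5. The chain comes from 3-furylmethyl Grignard plus geranyl chloride, then SeO2 oxidation of the terminal (E)-methyl. Ring order: carbocycle first (from the arene), butenolide last (from the furan).

## Route

**Step 1**
Reactants: 1, 3-furanmethanol
Product: 2, 3-(chloromethyl)furan
Conditions: MsCl, s-collidine, LiCl, DMF, 0 °C → rt
Reagents that add atoms: LiCl, [Li+].[Cl-] (chloride source; MsCl, CS(=O)(=O)Cl, is the activator)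
Why: In situ mesylation followed by SN2 chloride displacement (Collington–Meyers) gives the acid-sensitive furylmethyl chloride under buffered conditions.

**Step 2**
Reactants: 2, 3-(chloromethyl)furan; 3, geranyl chloride
Product: 4, dendrolasin, 3-[(3E)-4,8-dimethylnona-3,7-dien-1-yl]furan
Conditions: Mg, THF (Grignard of 2); then 3, Li2CuCl4 (3 mol %), THF, 0 °C
Reagents that add atoms: none
Why: Kochi-type Cu-catalysed Grignard/allylic chloride coupling attacks the primary (α) carbon and retains the E-alkene.

**Step 3**
Reactants: 4, dendrolasin
Product: 5, (2E,6E)-9-(furan-3-yl)-2,6-dimethylnona-2,6-dien-1-ol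
Conditions: SeO2 (0.5 equiv), t-BuOOH, salicylic acid (cat.), CH2Cl2, 0 °C → rt; then NaBH4, MeOH, 0 °C
Reagents that add atoms: SeO2, O=[Se]=O (t-BuOOH, CC(C)(C)OO, as re-oxidant)
Why: Sharpless SeO2 allylic oxidation (ene, then [2,3]-shift) hydroxylates the (E)-methyl of the terminal trisubstituted alkene; the borohydride work-up returns any over-oxidised enal to the alcohol.

**Step 4**
Reactants: 5
Product: 6, 3-[(3E,7E)-9-bromo-4,8-dimethylnona-3,7-dien-1-yl]furan
Conditions: CBr4, PPh3, CH2Cl2, −20 °C
Reagents that add atoms: CBr4, BrC(Br)(Br)Br
Why: Appel bromination of a primary allylic alcohol is SN2 and neutral, so the E-geometry and the furan survive.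

**Step 5**
Reactants: 7, 2,6-dimethylbenzoic acid
Product: 8, 1,2,6-trimethylcyclohexa-2,5-diene-1-carboxylic acid (achiral)
Conditions: Li, NH3(l)/THF, −78 °C; then MeI, −78 → −33 °C; H3O+
Reagents that add atoms: MeI, CI
Why: Birch reductive alkylation: the carboxylate directs ipso/para reduction and the resulting enolate is C-methylated, making the quaternary carbon flanked by the two vinylic methyls.

**Step 6**
Reactants: 8
Product: 9, (1,2,6-trimethylcyclohexa-2,5-dien-1-yl)methanol
Conditions: LiAlH4, THF, reflux
Reagents that add atoms: none
Why: Hydride reduction of the acid; the isolated trisubstituted alkenes are inert.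

**Step 7**
Reactants: 9
Product: 10, 6-(iodomethyl)-1,5,6-trimethylcyclohexa-1,4-diene
Conditions: PPh3, I2, imidazole, PhMe/MeCN, 60 °C
Reagents that add atoms: I2, II
Why: Appel-type iodination is an SN2 displacement on the alkoxyphosphonium, which avoids the neopentyl cation that would rearrange.

**Step 8**
Reactants: 10; 6
Product: 11, 3-[(3E,7E)-4,8-dimethyl-10-(1,2,6-trimethylcyclohexa-2,5-dien-1-yl)deca-3,7-dien-1-yl]furan
Conditions: 10, t-BuLi (2.1 equiv), Et2O/pentane, −78 °C; MgBr2·OEt2; then 6, Li2CuCl4 (5 mol %), THF, −78 → −20 °C
Reagents that add atoms: none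
Why: Li–I exchange at −78 °C (cold enough to suppress the homoallyl/cyclopropylcarbinyl shift), transmetalation and Kochi Cu-catalysed sp3–sp3 coupling at the α-carbon of the (E)-allylic bromide form the ring-CH2–CH2 bond with retention of alkene geometry.

**Step 9**
Reactants: 11
Product: 12, 4-[(3E,7E)-10-(furan-3-yl)-3,7-dimethyldeca-3,7-dien-1-yl]-3,4,5-trimethylcyclohexa-2,5-dien-1-one (achiral, mirror-symmetric)
Conditions: PDC, t-BuOOH, Celite, PhH, 10 °C → rt
Reagents that add atoms: tert-butyl hydroperoxide, CC(C)(C)OO (oxygen source; PDC is the Cr mediator)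
Why: Allylic oxidation (Schultz conditions for 2,5-cyclohexadienes) picks the only doubly allylic CH2, which is far weaker than the singly allylic chain C–H bonds.

**Step 10**
Reactants: 12
Product: 13, (4R,5R)-4-[(3E,7E)-10-(furan-3-yl)-3,7-dimethyldeca-3,7-dien-1-yl]-3,4,5-trimethylcyclohex-2-en-1-one
Conditions: CuCl/NaOt-Bu/(S)-p-Tol-BINAP (5 mol %), PMHS (1.1 equiv Si–H), PhMe, 0 °C; then TBAF, THF, 0 °C
Reagents that add atoms: none
Why: Proposed new method: a chiral L*CuH adds hydride to C5 of one of the two enantiotopic enone arms on the face syn to the C4 methyl (anti to the chain, which the flanking 3,5-methyls force to sit under the ring), so catalyst and substrate preferences reinforce and C4(R) and C5(R) are set together, while the silyl dienol ether formed blocks a second reduction; the closest known reactions are CuH asymmetric conjugate reduction of β,β-disubstituted cycloalkenones and desymmetrising conjugate additions to 4,4-disubstituted cyclohexadienones, and the ligand antipode is chosen as the opposite of the one that gives (R)-3-methylcyclohexanone and must be confirmed on first use.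

**Step 11**
Reactants: 13
Product: 14, 4-{(3E,7E)-4,8-dimethyl-10-[(1R,6R)-1,2,6-trimethyl-4-oxocyclohex-2-en-1-yl]deca-3,7-dien-1-yl}-5-hydroxyfuran-2(5H)-one (lactol epimers)
Conditions: O2, hν (visible), rose bengal (cat.), i-Pr2NEt, CH2Cl2, −78 °C
Reagents that add atoms: O2, O=O
Why: Singlet-oxygen [4+2] on the furan (much faster than the ene reaction of trisubstituted alkenes; the enone is inert), then base-induced Kornblum–DeLaMare opening at the unhindered C5–H (Faulkner conditions), gives the 4-alkyl-5-hydroxybutenolide regioisomer.

**Step 12**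
Reactants: 14
Product: 15, cyclolinteinone
Conditions: NaBH4 (1 equiv), EtOH/CH2Cl2, −78 → −40 °C; then 1 M HCl, rt
Reagents that add atoms: none
Why: The lactol reacts as its open aldehyde-carboxylate, which borohydride reduces at low temperature much faster than the hindered conjugated ketone; acidification lactonises the hydroxy acid to the 4-substituted 2(5H)-furanone without touching C4 or C5.

## Compound list

1 | 3-furanmethanol | OCc1ccoc1 | starting material
2 | 3-(chloromethyl)furan | ClCc1ccoc1 | intermediate
3 | geranyl chloride | CC(C)=CCC/C(C)=C/CCl | starting material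
4 | dendrolasin | CC(C)=CCC/C(C)=C/CCc1ccoc1 | intermediate
5 | (2E,6E)-9-(furan-3-yl)-2,6-dimethylnona-2,6-dien-1-ol | OC/C(C)=C/CC/C(C)=C/CCc1ccoc1 | intermediate
6 | 3-[(3E,7E)-9-bromo-4,8-dimethylnona-3,7-dien-1-yl]furan | BrC/C(C)=C/CC/C(C)=C/CCc1ccoc1 | intermediate
7 | 2,6-dimethylbenzoic acid | Cc1cccc(C)c1C(=O)O | starting material
8 | 1,2,6-trimethylcyclohexa-2,5-diene-1-carboxylic acid | CC1=CCC=C(C)C1(C)C(=O)O | intermediate
9 | (1,2,6-trimethylcyclohexa-2,5-dien-1-yl)methanol | CC1=CCC=C(C)C1(C)CO | intermediate
10 | 6-(iodomethyl)-1,5,6-trimethylcyclohexa-1,4-diene | CC1=CCC=C(C)C1(C)CI | intermediate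
11 | 3-[(3E,7E)-4,8-dimethyl-10-(1,2,6-trimethylcyclohexa-2,5-dien-1-yl)deca-3,7-dien-1-yl]furan | CC1=CCC=C(C)C1(C)CC/C(C)=C/CC/C(C)=C/CCc1ccoc1 | intermediate
12 | 4-[(3E,7E)-10-(furan-3-yl)-3,7-dimethyldeca-3,7-dien-1-yl]-3,4,5-trimethylcyclohexa-2,5-dien-1-one | CC1=CC(=O)C=C(C)C1(C)CC/C(C)=C/CC/C(C)=C/CCc1ccoc1 | intermediate
13 | (4R,5R)-4-[(3E,7E)-10-(furan-3-yl)-3,7-dimethyldeca-3,7-dien-1-yl]-3,4,5-trimethylcyclohex-2-en-1-one | CC1=CC(=O)C[C@@H](C)[C@@]1(C)CC/C(C)=C/CC/C(C)=C/CCc1ccoc1 | intermediate
14 | 5-hydroxybutenolide of 13 (lactol epimers) | CC1=CC(=O)C[C@@H](C)[C@@]1(C)CC/C(C)=C/CC/C(C)=C/CCC1=CC(=O)OC1O | intermediate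
15 | cyclolinteinone | CC1=CC(=O)C[C@@H](C)[C@@]1(C)CC/C(C)=C/CC/C(C)=C/CCC1=CC(=O)OC1 | target

## Summary

Total steps: 12. Longest linear sequence: 9 (steps 1–4, then 8–12); the ring branch (steps 5–7) is 3 steps before the union.

Steps most likely to fail, with fallbacks that change the approach:

1. **Step 10 (desymmetrising CuH reduction).** Risks are modest facial discrimination between the C4 methyl and the C4 CH2CH2R group, competing 1,2-reduction, and the unverified ligand sense. Fallback: set C5 alone on a substrate where diastereoselectivity does not matter, then build C4 by substrate control. Concretely: make the 4-methoxy p-quinol ether of the corresponding 4-alkyl-3,5-dimethylphenol (PhI(OAc)2/MeOH), reduce with CuH, cleave C4–OMe with SmI2 to the (5R)-β,γ-enone, then L-Selectride, OH-directed Simmons–Smith cyclopropanation, oxidation and acid-mediated cyclopropane opening to install the C4 methyl trans to the C5 methyl.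

2. **Step 8 (coupling of the ring-CH2 organometallic).** Risks are vinyl shift or ring expansion of the homoallylic organometallic and SN2′ attack on the bromide. Fallback: use the ring carbon as an electrophile instead. Oxidise 9 to the aldehyde, carry out a Wittig reaction with the phosphonium ylide made from 6, and reduce the new disubstituted alkene chemoselectively with diimide. Alternatively, Birch-alkylate 7 directly with the one-carbon-homologated chain iodide and reduce CO2H to CH3.

3. **Step 9 (bis-allylic oxidation with the furan and chain alkenes present).** Risk is oxidative loss of the furan or chain allylic oxidation. Fallback: change the order of events. Couple the Grignard from 10 with TBS-protected (2E,6E)-8-bromogeraniol, oxidise and desymmetrise on that robust substrate, then attach the heterocycle last (allylic bromide plus 3-furylmethylzinc under Pd, or B-alkyl Suzuki coupling with 4-bromo-2(5H)-furanone).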